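**Plan** (locants: cyclopentene C1 carries CH2OAc, C2 carries CHO, C3 is the ring stereocenter, C4 and C5 are the two CH2; Cα is the side-chain CH(CHO))
1. Cuts, in retrosynthetic order: side-chain CHO ⇐ CH2OH; enal C1=C2 with CHO on C2 ⇐ β-hydroxy acetal; C1–CH2OAc ⇐ spiro-epoxide on a C1 ketone; ring bond C3–C4 ⇐ alkyl radical from an opened cyclopropanol adding to an alkene; pyran C3=Cα ⇐ RCM; acetal C–O; cyclopropane ⇐ ester + EtMgBr; C2–CH(OMe)2 ⇐ auxiliary alkylation.
2. Enabling feature: the unsubstituted C4–C5 ethano unit hangs on the fully substituted C1, so C1/C4/C5 are stored as a cyclopropanol (C1 = carbinol carbon) whose strain-driven opening puts a radical on C4, 5-exo to C3. The 1,5-dialdehyde (CHO on C2 and on Cα) is tied as a six-membered cyclic acetal, so the closure builds a cis-fused cyclopenta[c]pyran.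
3. Forward order: C2 stereocenter → cyclopropanol → mixed acetal with the side-chain allylic alcohol → dihydropyran (RCM) → cyclopentanone ring (key step) → acetoxymethyl group and enal → side-chain aldehyde.
4. Stereochemistry: C2 comes from alkylation of the (R)-4-benzyloxazolidinone imide; it relays to C3 (forced cis ring fusion) and to Cα (hydrogen delivery anti to the new ring bond) and is then erased by the dehydration. The (E)-alkene comes from geranyl bromide.

Key step: step 8

Assumption: the acetal carbon (from step 6 on) and the carbinol carbon made in step 9 arise as epimer mixtures with no bearing on the target and are written without descriptors; some descriptors change between intermediates only because CIP priorities change.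

Step 1
Reactants: 1 (4R)-4-benzyl-1,3-oxazolidin-2-one; 2 (2E)-but-2-enoyl chloride
Product: 4 (4R)-4-benzyl-3-[(2E)-but-2-enoyl]-1,3-oxazolidin-2-one, via N-lithio oxazolidinone 3 (not isolated)
Conditions: n-BuLi, THF, −78 °C; then 2, −78 → 0 °C
Reagents that add atoms: none
Why: N-acylation of the lithiated auxiliary by the acid chloride is the standard entry to N-enoyl oxazolidinones and creates no stereocenter.

Step 2
Reactants: 4 (4R)-4-benzyl-3-[(2E)-but-2-enoyl]-1,3-oxazolidin-2-one
Product: 6 (4R)-4-benzyl-3-[(2S)-2-(dimethoxymethyl)but-3-enoyl]-1,3-oxazolidin-2-one, via chlorotitanium dienolate 5 (not isolated)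
Conditions: TiCl4, iPr2NEt, CH2Cl2, −78 → 0 °C; then HC(OMe)3, 0 °C
Reagents that add atoms: trimethyl orthoformate, COC(OC)OC
Why: Soft enolisation at the γ-carbon should give the chelated (Z)-dienolate, which the dimethoxycarbenium ion from the orthoester attacks at the α-carbon on the face opposite the benzyl group (deconjugative Evans-type titanium-enolate alkylation), setting C2 as (S) and bringing in the future ring-aldehyde carbon at the aldehyde oxidation level.

Step 3
Reactants: 6 (4R)-4-benzyl-3-[(2S)-2-(dimethoxymethyl)but-3-enoyl]-1,3-oxazolidin-2-one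
Product: 7 methyl (2S)-2-(dimethoxymethyl)but-3-enoate
Conditions: MeMgBr, MeOH, CH2Cl2, 0 °C (MeOMgBr formed in the flask)
Reagents that add atoms: methanol, CO
Why: Transesterification with MeOMgBr cleaves only the exocyclic imide carbonyl under weakly basic conditions that should leave the β,γ-alkene and the α-stereocenter in place, and the auxiliary 1 is recovered.

Step 4
Reactants: 7 methyl (2S)-2-(dimethoxymethyl)but-3-enoate
Product: 8 1-[(2R)-1,1-dimethoxybut-3-en-2-yl]cyclopropan-1-ol
Conditions: EtMgBr (3 equiv, slow addition), Ti(OiPr)4 (20 mol %), THF, 0 °C → rt; aq NH4Cl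
Reagents that add atoms: ethylmagnesium bromide, CC[Mg]Br
Why: Kulinkovich reaction, in which the titanacyclopropane from EtMgBr and Ti(OiPr)4 converts the ester into the cyclopropanol whose two CH2 groups become C4 and C5, without a base strong enough to touch C2.

Step 5
Reactants: 9 2-methylprop-2-en-1-ol; 10 geranyl bromide [(2E)-1-bromo-3,7-dimethylocta-2,6-diene]
Product: 12 (5E)-6,10-dimethyl-2-methylideneundeca-5,9-dien-1-ol, via dilithio dianion 11 (not isolated)
Conditions: n-BuLi (2.2 equiv), TMEDA, Et2O/hexane, 0 °C → rt; then 10, THF, −78 °C → rt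
Reagents that add atoms: none
Why: Double deprotonation of methallyl alcohol gives the symmetric 2-(oxidomethyl)allyl anion, which the primary allylic bromide should alkylate at carbon by SN2 with retention of the (E)-alkene.

Step 6
Reactants: 8 1-[(2R)-1,1-dimethoxybut-3-en-2-yl]cyclopropan-1-ol; 12 (5E)-6,10-dimethyl-2-methylideneundeca-5,9-dien-1-ol
Product: 15 1-[(2R)-1-{[(5E)-6,10-dimethyl-2-methylideneundeca-5,9-dien-1-yl]oxy}-1-methoxybut-3-en-2-yl]cyclopropan-1-ol, via silylated collidinium triflate 13 (not isolated), via silylated mixed acetal 14 (not isolated)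
Conditions: TMSOTf (2.5 equiv), 2,4,6-collidine, CH2Cl2, 0 °C; then 12; then K2CO3, MeOH, rt
Reagents that add atoms: none
Why: Silyl triflate and collidine turn one methoxy group of the dimethyl acetal into an N-(α-methoxyalkyl)collidinium leaving group that the primary allylic alcohol displaces (non-acidic mixed-acetal exchange), while the cyclopropanol is masked in the flask as its trimethylsilyl ether and freed again by methanolysis.

Step 7
Reactants: 15 1-[(2R)-1-{[(5E)-6,10-dimethyl-2-methylideneundeca-5,9-dien-1-yl]oxy}-1-methoxybut-3-en-2-yl]cyclopropan-1-ol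
Product: 16 1-[(3R)-5-[(3E)-4,8-dimethylnona-3,7-dien-1-yl]-2-methoxy-3,6-dihydro-2H-pyran-3-yl]cyclopropan-1-ol
Conditions: second-generation Grubbs catalyst (5 mol %), CH2Cl2, 40 °C
Reagents that add atoms: none
Why: Ring-closing metathesis should join the vinyl group and the 1,1-disubstituted alkene into the six-membered dihydropyran with loss of ethene, the trisubstituted chain alkenes being too hindered to compete.

Step 8
Reactants: 16 1-[(3R)-5-[(3E)-4,8-dimethylnona-3,7-dien-1-yl]-2-methoxy-3,6-dihydro-2H-pyran-3-yl]cyclopropan-1-ol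
Product: 19 (4R,4aS,7aS)-4-[(3E)-4,8-dimethylnona-3,7-dien-1-yl]-1-methoxy-3,4,4a,5,6,7a-hexahydrocyclopenta[c]pyran-7(1H)-one, via β-keto alkyl radical 17 (not isolated), via tertiary alkyl radical 18 (not isolated)
Conditions: [Ir(dF(CF3)ppy)2(5,5′-d(CF3)bpy)]PF6 (2 mol %), tetrabutylphosphonium dimethyl phosphate (20 mol %), 2,4,6-triisopropylbenzenethiol (5 mol %), PhCF3 (0.02 M), blue LEDs, rt
Reagents that add atoms: none
Why: The excited trivalent-iridium photocatalyst and the phosphate base remove the cyclopropanol O–H by proton-coupled electron transfer, and the alkoxy radical undergoes strain-driven β-scission to the primary β-keto radical 17, whose carbonyl carbon is the former carbinol carbon (C1) and whose CH2CH2 unit is C5–C4. Radical 17 adds to the CH terminus of the ring alkene (C3) in a 5-exo-trig closure that forms the cyclopentanone ring fused to the pyran, and the tertiary radical 18 takes a hydrogen atom from the thiol, which the reduced photocatalyst and the protonated base regenerate, so the step is a redox-neutral isomerisation. The closest known reaction types are the photocatalytic PCET ring-opening of cyclic alcohols with thiol termination and the classical 5-exo cyclisation of cyclopropanol-derived β-keto radicals onto alkenes. C3 is controlled by C2: the three-atom tether on the allylic carbon can reach the neighbouring alkene carbon only on its own face, so the ring fusion must be cis. Cα is controlled in the termination: the bulky thiol should deliver hydrogen to the planar radical on the face opposite the new C3–C4 bond (convex face of the cis-fused bicycle), which leaves the side chain cis to that bond as the target requires. The step needs attack at C3 and not Cα (secured by 5-exo geometry and the fully substituted Cα) and ring closure faster than hydrogen transfer to 17 (secured by low thiol loading and dilution).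

Step 9
Reactants: 19 (4R,4aS,7aS)-4-[(3E)-4,8-dimethylnona-3,7-dien-1-yl]-1-methoxy-3,4,4a,5,6,7a-hexahydrocyclopenta[c]pyran-7(1H)-one
Product: 21 (4R,4aS,7aR)-4-[(3E)-4,8-dimethylnona-3,7-dien-1-yl]-1-methoxyhexahydro-1H-spiro[cyclopenta[c]pyran-7,2′-oxirane], via lithium chlorohydrin alkoxide 20 (not isolated)
Conditions: ClCH2I, MeLi·LiBr, THF, −78 °C → rt
Reagents that add atoms: chloroiodomethane, ClCI
Why: Chloromethyllithium formed in the flask should add to the ketone at −78 °C faster than it enolises the β-keto acetal, and the chlorohydrin alkoxide closes to the spiro-epoxide on warming, which places the future acetoxymethyl carbon on C1.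

Step 10
Reactants: 21 (4R,4aS,7aR)-4-[(3E)-4,8-dimethylnona-3,7-dien-1-yl]-1-methoxyhexahydro-1H-spiro[cyclopenta[c]pyran-7,2′-oxirane]
Product: 22 [(4R,4aS,7aR)-4-[(3E)-4,8-dimethylnona-3,7-dien-1-yl]-7-hydroxy-1-methoxyoctahydrocyclopenta[c]pyran-7-yl]methyl acetate
Conditions: AcOH, CsOAc, DMF, 80 °C
Reagents that add atoms: acetic acid, CC(=O)O
Why: Buffered acetate should open the 2,2-disubstituted epoxide by SN2 attack at its CH2 carbon, giving the primary acetate beside a tertiary alcohol while the other primary oxygen is still locked in the cyclic acetal.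

Step 11
Reactants: 22 [(4R,4aS,7aR)-4-[(3E)-4,8-dimethylnona-3,7-dien-1-yl]-7-hydroxy-1-methoxyoctahydrocyclopenta[c]pyran-7-yl]methyl acetate
Product: 25 [(3S)-2-formyl-3-[(2R,5E)-1-hydroxy-6,10-dimethylundeca-5,9-dien-2-yl]cyclopent-1-en-1-yl]methyl acetate, via lactol 23 (not isolated), via β-hydroxy aldehyde 24 (not isolated)
Conditions: p-TsOH·H2O (10 mol %), acetone/H2O (10:1), 40 °C
Reagents that add atoms: water, O
Why: Aqueous acid hydrolyses the cyclic methyl acetal, and the β-hydroxy aldehyde so released should lose water through its enol to the conjugated tetrasubstituted enal (aldol-type dehydration), which erases the relay center C2 and the carbinol center while C3 and Cα cannot enolise at this stage.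

Step 12
Reactants: 25 [(3S)-2-formyl-3-[(2R,5E)-1-hydroxy-6,10-dimethylundeca-5,9-dien-2-yl]cyclopent-1-en-1-yl]methyl acetate
Product: 26 [(3S)-3-[(2R,5E)-6,10-dimethyl-1-oxoundeca-5,9-dien-2-yl]-2-formylcyclopent-1-en-1-yl]methyl acetate
Conditions: Dess–Martin periodinane, NaHCO3, CH2Cl2, 0 °C → rt
Reagents that add atoms: none
Why: Buffered Dess–Martin oxidation should convert the primary alcohol of the open hydroxy enal (favoured over its lactol by the conjugation of the aldehyde) into the α-branched aldehyde without epimerising Cα and leave the enal and the allylic acetate untouched.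

**Compound list**
1 | (4R)-4-benzyl-1,3-oxazolidin-2-one | O=C1N[C@H](Cc2ccccc2)CO1 | starting material
2 | (2E)-but-2-enoyl chloride | C/C=C/C(Cl)=O | starting material
3 | lithium (4R)-4-benzyl-2-oxo-1,3-oxazolidin-3-ide | [Li+].O=C1[N-][C@H](Cc2ccccc2)CO1 | intermediate
4 | (4R)-4-benzyl-3-[(2E)-but-2-enoyl]-1,3-oxazolidin-2-one | C/C=C/C(=O)N1[C@H](Cc2ccccc2)COC1=O | intermediate
5 | trichlorotitanium (Z)-dienolate of 4 (vinyl cis to O–Ti) | C=C/C=C(\O[Ti](Cl)(Cl)Cl)N1[C@H](Cc2ccccc2)COC1=O | intermediate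
6 | (4R)-4-benzyl-3-[(2S)-2-(dimethoxymethyl)but-3-enoyl]-1,3-oxazolidin-2-one | C=C[C@@H](C(OC)OC)C(=O)N1[C@H](Cc2ccccc2)COC1=O | intermediate
7 | methyl (2S)-2-(dimethoxymethyl)but-3-enoate | C=C[C@@H](C(OC)OC)C(=O)OC | intermediate
8 | 1-[(2R)-1,1-dimethoxybut-3-en-2-yl]cyclopropan-1-ol | C=C[C@@H](C(OC)OC)C1(O)CC1 | intermediate
9 | 2-methylprop-2-en-1-ol | CC(=C)CO | starting material
10 | geranyl bromide, (2E)-1-bromo-3,7-dimethylocta-2,6-diene | BrC/C=C(\C)CCC=C(C)C | starting material
11 | dilithium 2-(oxidomethyl)prop-2-en-1-ide (dianion of 9) | [Li+].[Li+].[CH2-]C(=C)C[O-] | intermediate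
12 | (5E)-6,10-dimethyl-2-methylideneundeca-5,9-dien-1-ol | OCC(=C)CC/C=C(\C)CCC=C(C)C | intermediate
13 | 1-[(2R)-1-methoxy-2-{1-[(trimethylsilyl)oxy]cyclopropyl}but-3-en-1-yl]-2,4,6-trimethylpyridin-1-ium trifluoromethanesulfonate | C=C[C@@H](C(OC)[n+]1c(C)cc(C)cc1C)C1(O[Si](C)(C)C)CC1.[O-]S(=O)(=O)C(F)(F)F | intermediate
14 | trimethylsilyl ether of 15 (at the cyclopropanol oxygen) | C=C[C@@H](C(OC)OCC(=C)CC/C=C(\C)CCC=C(C)C)C1(O[Si](C)(C)C)CC1 | intermediate
15 | 1-[(2R)-1-{[(5E)-6,10-dimethyl-2-methylideneundeca-5,9-dien-1-yl]oxy}-1-methoxybut-3-en-2-yl]cyclopropan-1-ol | C=C[C@@H](C(OC)OCC(=C)CC/C=C(\C)CCC=C(C)C)C1(O)CC1 | intermediate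
16 | 1-[(3R)-5-[(3E)-4,8-dimethylnona-3,7-dien-1-yl]-2-methoxy-3,6-dihydro-2H-pyran-3-yl]cyclopropan-1-ol | OC1(CC1)[C@H]2C=C(CC/C=C(\C)CCC=C(C)C)COC2OC | intermediate
17 | 3-[(3S)-5-[(3E)-4,8-dimethylnona-3,7-dien-1-yl]-2-methoxy-3,6-dihydro-2H-pyran-3-yl]-3-oxopropyl radical | [CH2]CC(=O)[C@H]1C=C(CC/C=C(\C)CCC=C(C)C)COC1OC | intermediate
18 | cis-fused 4-[(3E)-4,8-dimethylnona-3,7-dien-1-yl]-1-methoxy-7-oxooctahydrocyclopenta[c]pyran-4-yl radical (ring fusion as in 19) | COC1OC[C](CC/C=C(\C)CCC=C(C)C)[C@@H]2CCC(=O)[C@H]12 | intermediate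
19 | (4R,4aS,7aS)-4-[(3E)-4,8-dimethylnona-3,7-dien-1-yl]-1-methoxy-3,4,4a,5,6,7a-hexahydrocyclopenta[c]pyran-7(1H)-one | COC1OC[C@H](CC/C=C(\C)CCC=C(C)C)[C@@H]2CCC(=O)[C@H]12 | intermediate
20 | lithium (4R,4aS,7aR)-7-(chloromethyl)-4-[(3E)-4,8-dimethylnona-3,7-dien-1-yl]-1-methoxyoctahydrocyclopenta[c]pyran-7-olate | [Li+].COC1OC[C@H](CC/C=C(\C)CCC=C(C)C)[C@@H]2CCC([O-])(CCl)[C@H]12 | intermediate
21 | (4R,4aS,7aR)-4-[(3E)-4,8-dimethylnona-3,7-dien-1-yl]-1-methoxyhexahydro-1H-spiro[cyclopenta[c]pyran-7,2′-oxirane] | COC1OC[C@H](CC/C=C(\C)CCC=C(C)C)[C@@H]2CCC3(CO3)[C@H]12 | intermediate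
22 | [(4R,4aS,7aR)-4-[(3E)-4,8-dimethylnona-3,7-dien-1-yl]-7-hydroxy-1-methoxyoctahydrocyclopenta[c]pyran-7-yl]methyl acetate | COC1OC[C@H](CC/C=C(\C)CCC=C(C)C)[C@@H]2CCC(O)(COC(C)=O)[C@H]12 | intermediate
23 | [(4R,4aS,7aR)-4-[(3E)-4,8-dimethylnona-3,7-dien-1-yl]-1,7-dihydroxyoctahydrocyclopenta[c]pyran-7-yl]methyl acetate (lactol) | OC1OC[C@H](CC/C=C(\C)CCC=C(C)C)[C@@H]2CCC(O)(COC(C)=O)[C@H]12 | intermediate
24 | {(2R,3S)-2-formyl-1-hydroxy-3-[(2R,5E)-1-hydroxy-6,10-dimethylundeca-5,9-dien-2-yl]cyclopentyl}methyl acetate (ring-opened form of 23) | CC(=O)OCC1(O)CC[C@@H]([C@H](CO)CC/C=C(\C)CCC=C(C)C)[C@H]1C=O | intermediate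
25 | [(3S)-2-formyl-3-[(2R,5E)-1-hydroxy-6,10-dimethylundeca-5,9-dien-2-yl]cyclopent-1-en-1-yl]methyl acetate | CC(=O)OCC1=C(C=O)[C@H]([C@H](CO)CC/C=C(\C)CCC=C(C)C)CC1 | intermediate
26 | [(3S)-3-[(2R,5E)-6,10-dimethyl-1-oxoundeca-5,9-dien-2-yl]-2-formylcyclopent-1-en-1-yl]methyl acetate | CC(=O)OCC1=C(C=O)[C@H]([C@H](C=O)CC/C=C(\C)CCC=C(C)C)CC1 | target

**Count and risks**
Total step count: 12. Longest linear sequence: 11 steps (steps 1–4 and 6–12); step 5 makes the second fragment.

Steps most likely to fail: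

1. Step 8. Hydrogen transfer from the thiol to the primary radical, or a 1,5-hydrogen shift from the acetal C–H, may outrun ring closure. Thiyl radicals may also add reversibly to the chain alkene and scramble its (E)-geometry, and the last hydrogen delivery may show incomplete facial bias. Fallback, from 16 back to 19: Et2Zn in THF should convert the cyclopropanol into the zinc homoenolate ethyl{3-[(3S)-5-[(3E)-4,8-dimethylnona-3,7-dien-1-yl]-2-methoxy-3,6-dihydro-2H-pyran-3-yl]-3-oxopropyl}zinc F4. Iodine at −78 °C should then cleave the carbon–zinc bond of F4 to 3-iodo-1-[(3S)-5-[(3E)-4,8-dimethylnona-3,7-dien-1-yl]-2-methoxy-3,6-dihydro-2H-pyran-3-yl]propan-1-one F5. Slow addition of (Me3Si)3SiH with Et3B/air to F5 in toluene at −20 °C runs the same 5-exo closure as a thiol-free silyl-radical chain through radicals 17 and 18 to 19. F5 has C2 next to a ketone and would be kept cold and free of base.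

2. Step 2. The electrophile may attack the γ-carbon of the dienolate, or the product may lose methanol to a β-methoxyacryloyl imide; either erases C2. Fallback, from 1 back to 6: N-acylation of 1 (n-BuLi; 4-(phenylselanyl)butanoyl chloride) gives (4R)-4-benzyl-3-[4-(phenylselanyl)butanoyl]-1,3-oxazolidin-2-one F1. F1 is a saturated imide in which only α-attack is possible, and TiCl4/iPr2NEt/HC(OMe)3 should alkylate it to (4R)-4-benzyl-3-[(2S)-2-(dimethoxymethyl)-4-(phenylselanyl)butanoyl]-1,3-oxazolidin-2-one F2. H2O2/pyridine in CH2Cl2 oxidises F2 to the selenoxide (4R)-4-benzyl-3-[(2S)-2-(dimethoxymethyl)-4-(phenylseleninyl)butanoyl]-1,3-oxazolidin-2-one F3. Syn-elimination of F3 at rt installs the vinyl group and gives 6.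

3. Step 10. SN2 attack of acetate at the hindered CH2 may be slow, so that opening at the tertiary carbon, rearrangement of the epoxide to an aldehyde or exchange at the acetal takes over. Fallback, from 19 back to 22: addition of ClMgCH2SiMe2(OiPr) to the ketone in THF at −78 °C gives the β-hydroxysilane (4R,4aS,7aR)-4-[(3E)-4,8-dimethylnona-3,7-dien-1-yl]-7-{[dimethyl(propan-2-yloxy)silyl]methyl}-1-methoxyoctahydrocyclopenta[c]pyran-7-ol F6. Tamao–Fleming oxidation of F6 (KF, KHCO3, H2O2, THF/MeOH) gives the diol (4R,4aS,7aR)-4-[(3E)-4,8-dimethylnona-3,7-dien-1-yl]-7-(hydroxymethyl)-1-methoxyoctahydrocyclopenta[c]pyran-7-ol F7. Ac2O/pyridine acetylates only the primary hydroxyl of F7 and gives 22.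

Further compounds
F1 | step 2 | (4R)-4-benzyl-3-[4-(phenylselanyl)butanoyl]-1,3-oxazolidin-2-one | O=C(CCC[Se]c1ccccc1)N1[C@H](Cc2ccccc2)COC1=O
F2 | step 2 | (4R)-4-benzyl-3-[(2S)-2-(dimethoxymethyl)-4-(phenylselanyl)butanoyl]-1,3-oxazolidin-2-one | c1ccccc1[Se]CC[C@@H](C(OC)OC)C(=O)N1[C@H](Cc2ccccc2)COC1=O
F3 | step 2 | (4R)-4-benzyl-3-[(2S)-2-(dimethoxymethyl)-4-(phenylseleninyl)butanoyl]-1,3-oxazolidin-2-one | O=[Se](CC[C@@H](C(OC)OC)C(=O)N1[C@H](Cc2ccccc2)COC1=O)c1ccccc1
F4 | step 8 | ethyl{3-[(3S)-5-[(3E)-4,8-dimethylnona-3,7-dien-1-yl]-2-methoxy-3,6-dihydro-2H-pyran-3-yl]-3-oxopropyl}zinc | CC[Zn]CCC(=O)[C@H]1C=C(CC/C=C(\C)CCC=C(C)C)COC1OC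
F5 | step 8 | 3-iodo-1-[(3S)-5-[(3E)-4,8-dimethylnona-3,7-dien-1-yl]-2-methoxy-3,6-dihydro-2H-pyran-3-yl]propan-1-one | ICCC(=O)[C@H]1C=C(CC/C=C(\C)CCC=C(C)C)COC1OC
F6 | step 10 | (4R,4aS,7aR)-4-[(3E)-4,8-dimethylnona-3,7-dien-1-yl]-7-{[dimethyl(propan-2-yloxy)silyl]methyl}-1-methoxyoctahydrocyclopenta[c]pyran-7-ol | COC1OC[C@H](CC/C=C(\C)CCC=C(C)C)[C@@H]2CCC(O)(C[Si](C)(C)OC(C)C)[C@H]12
F7 | step 10 | (4R,4aS,7aR)-4-[(3E)-4,8-dimethylnona-3,7-dien-1-yl]-7-(hydroxymethyl)-1-methoxyoctahydrocyclopenta[c]pyran-7-ol | COC1OC[C@H](CC/C=C(\C)CCC=C(C)C)[C@@H]2CCC(O)(CO)[C@H]12
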